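The numbers in the tables were generated by integration from invented constants; the scatter is artificial.

Take time first: 40 h lies later than any reading, so do not stretch the curve of the asked flask, birch; bracket it.

| flask | electrophile | nucleophile | solid base | remark | time |
|---|---|---|---|---|---|
| birch | 0.80 M | 0.80 equiv | 0.80 equiv | the very flask that is asked about, followed so far |  |
| oak | 0.80 M | 0.80 equiv | 0.54 equiv | run made earlier |  |
| flask | 0.80 M | 0.800 equiv | 0.800 equiv |  | 40 h |

| run | time / h | electrophile / % | target / % |
|---|---|---|---|
| birch | 1.00 | 49.1 | 43.8 |
| birch | 1.33 | 46.4 | 44.9 |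
| birch | 2.00 | 42.7 | 44.5 |
| birch | 3.00 | 38.0 | 43.7 |
| birch | 5.00 | 32.6 | 43.8 |
| birch | 8.00 | 27.0 | 45.2 |
| birch | 12.0 | 22.7 | 46.7 |
| oak | 0.833 | 50.3 | 43.4 |
| oak | 2.50 | 40.1 | 44.6 |
| oak | 5.00 | 32.8 | 44.6 |
| oak | 6.00 | 31.2 | 44.0 |
| oak | 10.0 | 25.0 | 46.2 |
| oak | 12.0 | 22.7 | 47.1 |
| oak | 15.0 | 21.2 | 48.3 |

(readings scatter by 0.5 percentage points)

* part of the electrophile that has reacted at 40 h
* share of the unused nucleophile that is free and not bound as protonated nucleophile, at 40 h

- given per volume of solution although it is solid: solid base
- the numbers in the tables scatter with a standard deviation of 0.5 percentage points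
- at the start none of the solid base is in solution
- the earlier runs do not show how much of nucleophile is bound; that part of a forecast is a guess

Bound the part reacted from below. Electrophile falls from reading to reading in both runs, and oak, with less solid base, tracks birch (32.8% against 32.6% at 5.00 h), so oak's last reading puts it at about 78.8%. Bound it from above by assuming that each electrophile reacted takes one nucleophile, the limiting reagent. This gives the nucleophile ceiling, the part reacted that equals the equivalents of nucleophile charged, 80.0%.

Tighten in powers of ten. Oak's gap to the ceiling is 13 percentage points at 5.00 h and 1.2 points at 15.0 h, one power of ten per 9.73 h, though the scatter weighs heavily on the smaller gap. Continued to 40 h, the gap is about 0.0032 points, so I commit to the ceiling. The runs do not show how much nucleophile is bound, so I bracket no free share.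

The forecast says 87% reacted and 50% free. It stands above my ceiling, on its own grounds: “Extrapolating gives about 11–14% electrophile left at 40 h”.

Birch gives 80.0% reacted and 47.7% free.

    electrophile + nucleophile → acid set free + target (k = 9.24 /M/h)
    nucleophile + acid set free ⇌ protonated nucleophile, settled at all times (K = 69.1 /M)
    acid set free + free base ⇌ salt of the base, settled at all times (K = 282 /M)
    target ⇌ isomer of the product (K = 0.680, k = 0.215 /h)
    solid base ⇌ free base, rate k5*(cs5 - [free base]) while solid is left; crystals form when [free base] > cs5 (solubility = 0.0560 M, k = 0.479 /h)
    acid set free → by-product carried off (k = 0.150 /h)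

Birch ends on its ceiling of 80.0%, with 20% of the electrophile and 0% of the nucleophile left, and target at 47.6% beside isomer of the product at 32.4%. Carry the ceiling to the neighbouring flask, charged with 0.200 equiv of nucleophile, and reckon 20.0% reacted. That flask gives 20.0%, and 80.0% of its electrophile stands unreacted at 40.0 h.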